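**Strategy.** Everything rests on disconnecting the O–C7' bond of the dihydrofuran. The target carries a 4-hydroxyphenyl group on C7', and C7' sits one carbon (C8') away from the a5 oxygen of ring A. A flavin oxidase that accepts only free 4-alkylphenols can therefore turn the C7' methylene into a para-quinone methide, which the a5 phenol closes by 5-exo oxa-Michael addition, forming the ring, the bond and the C7' stereocentre in one operation. The precursor is the (7S,8'S) dibenzosuberane with a 4-hydroxybenzyl group on C8', a free a5 hydroxyl, and methyl ethers on the other oxygens that keep C7 and C8' from being oxidised. Both earlier stereocentres come from catalyst-controlled reductions.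

Key step: step 10

Labels: C7 is the seven-ring CH carrying the 4-oxyphenyl group and C8 the seven-ring CH2. C8' and C7' are C3 and C2 of the dihydrofuran. Ring A is the benzene ring fused to the dihydrofuran (a1 bears C8, a3 an oxygen, a5 the ring oxygen, a6 bears C8'). Ring D is the other resorcinol ring (d1 bears C8', d3 and d5 oxygen, d6 bears C7).

Remark on configuration: recomputed from the structures, 19 is (C7 S, C8' S) with the benzyl group anti to the C7 aryl on the seven-membered ring. 21 and 22 are (7S,7'S,8'S) with the two aryl groups on the dihydrofuran trans. These assignments are mutually consistent.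

Remark on the precursor: the methyl ethers on the C7 aryl, a3 and d3 are essential, because a free hydroxyl there would lie para to C7–H or C8'–H and give the oxidase a second site. The free a5 hydroxyl has only hydrogen para to it. The d5 ether is a spectator.

Remark on the catalysts: the antipode of the iridium ligand (step 4) and of the phosphoric acid (step 8) that gives the drawn configuration is the one used. The sense is to be confirmed on the first run.

Step 1
Reactants: 1 methyl 3,5-dimethoxybenzoate; 2 4-methoxybenzoyl chloride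
Product: 3 methyl 3,5-dimethoxy-2-(4-methoxybenzoyl)benzoate
Conditions: AlCl3 (1.2 equiv), CH2Cl2, 0 → 25 °C
Reagents that add atoms: none
Why: Friedel–Crafts acylation, in which the 4-methoxybenzoyl cation attacks C2 of 1 (ortho to one methoxy group and para to the other) rather than C4, which is shielded between two methoxy groups, and the mild conditions should spare the methyl ethers.

Step 2
Reactants: 3 methyl 3,5-dimethoxy-2-(4-methoxybenzoyl)benzoate; 4 3,5-dimethoxybenzyl chloride
Product: 7 racemic 3-(3,5-dimethoxybenzyl)-4,6-dimethoxy-3-(4-methoxyphenyl)isobenzofuran-1(3H)-one, via Grignard reagent 5 (not isolated), via chloromagnesium alkoxide 6 (not isolated)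
Conditions: 4, Mg, THF, 0 °C; then 3, THF, −78 → 0 °C; aq NH4Cl
Reagents that add atoms: none
Why: Grignard 1,2-addition to the diaryl ketone, which should outpace attack on the flanked ester, followed by lactonisation of alkoxide 6 onto the ortho ester (the classical route from 2-aroylbenzoates to 3,3-disubstituted phthalides); the new centre is racemic and is erased in step 3.

Step 3
Reactants: 7 racemic 3-(3,5-dimethoxybenzyl)-4,6-dimethoxy-3-(4-methoxyphenyl)isobenzofuran-1(3H)-one
Product: 8 (Z)-2-[2-(3,5-dimethoxyphenyl)-1-(4-methoxyphenyl)ethenyl]-3,5-dimethoxybenzoic acid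
Conditions: KOtBu (2.5 equiv), THF/DMSO, 0 → 40 °C; then 1 M HCl to pH 4, 0 °C; crystallisation
Reagents that add atoms: none
Why: Base-induced β-elimination (E2) of the lactone, in which the tertiary, doubly benzylic C7–O bond is a good carboxylate nucleofuge and only C8 carries β-hydrogens; the Z isomer (4-methoxystilbene unit trans, the di-ortho-substituted ring D twisted out of plane) should be favoured and is purified by crystallisation, any E isomer being returned to 7 by a trace of acid.

Step 4
Reactants: 8 (Z)-2-[2-(3,5-dimethoxyphenyl)-1-(4-methoxyphenyl)ethenyl]-3,5-dimethoxybenzoic acid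
Product: 9 (S)-2-[2-(3,5-dimethoxyphenyl)-1-(4-methoxyphenyl)ethyl]-3,5-dimethoxybenzoic acid
Conditions: H2 (6 atm), [Ir(cod)(L)][B(C6H3(CF3)2)4] (1 mol %; L = SIPHOX spiro phosphine–oxazoline of like axial and central configuration, the enantiomer that gives 7S), NEt3 (0.5 equiv), MeOH, 45 °C
Reagents that add atoms: none
Why: Carboxy-directed iridium-catalysed asymmetric hydrogenation of a 1,1-diaryl alkene, in which the carboxylate on ring D anchors the substrate on iridium so that the chiral spiro ligand decides which face of C7 receives hydrogen, setting C7 as S.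

Step 5
Reactants: 9 (S)-2-[2-(3,5-dimethoxyphenyl)-1-(4-methoxyphenyl)ethyl]-3,5-dimethoxybenzoic acid
Product: 11 (S)-1,3,6,8-tetramethoxy-11-(4-methoxyphenyl)-10,11-dihydro-5H-dibenzo[a,d][7]annulen-5-one, via mixed trifluoroacetic anhydride 10 (not isolated)
Conditions: TFAA (2 equiv), CH2Cl2, 0 → 25 °C
Reagents that add atoms: none
Why: Intramolecular Friedel–Crafts acylation through mixed anhydride 10, in which ring A attacks through a6 (ortho and para to its two methoxy groups) and closes the seven-membered ketone, while the anisyl ring offers only positions meta to its methoxy group and C7 has no path to epimerise under these mild conditions.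

Step 6
Reactants: 11 (S)-1,3,6,8-tetramethoxy-11-(4-methoxyphenyl)-10,11-dihydro-5H-dibenzo[a,d][7]annulen-5-one
Product: 12 (S)-6-hydroxy-1,3,8-trimethoxy-11-(4-methoxyphenyl)-10,11-dihydro-5H-dibenzo[a,d][7]annulen-5-one (free a5 hydroxyl)
Conditions: BCl3 (1.2 equiv), CH2Cl2, −78 → 0 °C; then H2O
Reagents that add atoms: none
Why: Chelation-controlled ether cleavage, in which BCl3 bridges the C8' carbonyl oxygen and the a5 methoxy oxygen ortho to it in a six-membered chelate, so only this methyl ether is cleaved and the other four, none of which is ortho to the ketone, remain.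

Step 7
Reactants: 12 (S)-6-hydroxy-1,3,8-trimethoxy-11-(4-methoxyphenyl)-10,11-dihydro-5H-dibenzo[a,d][7]annulen-5-one; 13 4-(benzyloxy)benzyl chloride
Product: 16 (S)-5-[4-(benzyloxy)benzylidene]-2,7,9-trimethoxy-10-(4-methoxyphenyl)-10,11-dihydro-5H-dibenzo[a,d][7]annulen-4-ol (E and Z isomers about C8'=C7'), via Grignard reagent 14 (not isolated), via tertiary carbinol 15 (not isolated)
Conditions: 13, Mg, THF, 0 °C; then 12 (14 in 3.5 equiv), THF, 0 → 40 °C; aq NH4Cl; then TsOH (5 mol %), CH2Cl2, 25 °C
Reagents that add atoms: none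
Why: Grignard addition to the ketone of the magnesium phenolate (the first equivalent of 14 is spent on the phenol) gives carbinol 15, whose tertiary, doubly benzylic hydroxyl is lost on acid treatment (E1) toward C7', the only neighbour with hydrogen, to give the triaryl alkene.

Step 8
Reactants: 16 (S)-5-[4-(benzyloxy)benzylidene]-2,7,9-trimethoxy-10-(4-methoxyphenyl)-10,11-dihydro-5H-dibenzo[a,d][7]annulen-4-ol
Product: 18 (5S,10S)-5-[4-(benzyloxy)benzyl]-2,7,9-trimethoxy-10-(4-methoxyphenyl)-10,11-dihydro-5H-dibenzo[a,d][7]annulen-4-ol, via ortho-quinone methide 17 (not isolated)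
Conditions: TRIP [3,3'-bis(2,4,6-triisopropylphenyl)-1,1'-binaphthyl-2,2'-diyl hydrogen phosphate] (5 mol %, antipode chosen for the 8'S configuration), Hantzsch ester (diethyl 2,6-dimethyl-1,4-dihydropyridine-3,5-dicarboxylate, 1.3 equiv), PhCF3, 25 °C
Reagents that add atoms: none
Why: Chiral phosphoric acid-catalysed asymmetric transfer hydrogenation of an ortho-hydroxy 1,1-diaryl alkene, in which the acid protonates C7' of either alkene isomer to give the hydrogen-bonded ortho-quinone methide 17 and the Hantzsch ester delivers hydride to C8' on the face chosen by the catalyst, placing H syn and the benzyl group anti to the C7 aryl (C8' S).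

Step 9
Reactants: 18 (5S,10S)-5-[4-(benzyloxy)benzyl]-2,7,9-trimethoxy-10-(4-methoxyphenyl)-10,11-dihydro-5H-dibenzo[a,d][7]annulen-4-ol
Product: 19 (5S,10S)-5-(4-hydroxybenzyl)-2,7,9-trimethoxy-10-(4-methoxyphenyl)-10,11-dihydro-5H-dibenzo[a,d][7]annulen-4-ol (the key-step precursor; C7 S, C8' S)
Conditions: H2 (1 atm), Pd/C (10 wt %), EtOAc/MeOH, 25 °C
Reagents that add atoms: none
Why: Hydrogenolysis of the benzyl aryl ether over palladium; methyl ethers, free phenols and both stereocentres are inert.

Step 10
Reactants: 19 (5S,10S)-5-(4-hydroxybenzyl)-2,7,9-trimethoxy-10-(4-methoxyphenyl)-10,11-dihydro-5H-dibenzo[a,d][7]annulen-4-ol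
Product: 21 ampelopsin B tetramethyl ether carrying the free 4-hydroxyphenyl group on C7' (7S,7'S,8'S), via para-quinone methide 20 (not isolated)
Conditions: engineered vanillyl-alcohol oxidase variant (FAD enzyme, enlarged substrate pocket), O2 (air, 1 atm), catalase, potassium phosphate buffer pH 8.0, 10% acetone, 30 °C
Reagents that add atoms: none
Why: Proposed new method: the oxidase binds the 4-hydroxybenzyl group of 19 as its phenolate, the oxidised flavin takes hydride from C7' to give para-quinone methide 20, O2 reoxidises the flavin, and the a5 phenol, held next to C7' through C8', adds to the methide carbon and restores the arene. The closest known reaction type is the dehydrogenation of 4-alkylphenols to para-quinone methides by vanillyl-alcohol oxidase and eugenol oxidase, where water is the usual trap; an intramolecular phenol trap on a substrate this large is unprecedented and calls for an engineered active site. The dihydrofuran closes in a 5-exo-trig oxa-Michael mode, forming the O–C7' bond. The new stereocentre C7' is controlled by C8': the aryl group takes the face trans to ring D on the five-membered ring, and because the addition can revert through the quinone methide the trans isomer is also the thermodynamic one. The step needs site selectivity among four benzylic positions and three electron-rich rings, and this is secured because only the C7' aryl carries a free para hydroxyl with a benzylic hydrogen, while the C7 aryl, a3 and d3 are methyl ethers and the free a5 hydroxyl has only hydrogen para to it.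

Step 11
Reactants: 21 ampelopsin B tetramethyl ether carrying the free 4-hydroxyphenyl group on C7'
Product: 22 ampelopsin B
Conditions: BBr3 (10 equiv), CH2Cl2, −78 → 0 °C; then H2O
Reagents that add atoms: none
Why: Lewis acid cleavage of the four aryl methyl ethers with BBr3 (bromide attacks the methyl group of each ether–boron adduct); if the benzylic C7'–O bond ionises it should reclose to the trans dihydrofuran fixed by C8', and C7 and C8' are not affected.

**Compound list**

1 | methyl 3,5-dimethoxybenzoate | COC(=O)c1cc(OC)cc(OC)c1 | starting material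
2 | 4-methoxybenzoyl chloride | COc1ccc(C(Cl)=O)cc1 | starting material
3 | methyl 3,5-dimethoxy-2-(4-methoxybenzoyl)benzoate | COC(=O)c1cc(OC)cc(OC)c1C(=O)c1ccc(OC)cc1 | intermediate
4 | 3,5-dimethoxybenzyl chloride | COc1cc(CCl)cc(OC)c1 | starting material
5 | 3,5-dimethoxybenzylmagnesium chloride | COc1cc(C[Mg]Cl)cc(OC)c1 | intermediate (not isolated)
6 | chloromagnesium alkoxide from addition of 5 to the ketone of 3 (racemic) | COC(=O)c1cc(OC)cc(OC)c1C(O[Mg]Cl)(Cc1cc(OC)cc(OC)c1)c1ccc(OC)cc1 | intermediate (not isolated)
7 | racemic 3-(3,5-dimethoxybenzyl)-4,6-dimethoxy-3-(4-methoxyphenyl)isobenzofuran-1(3H)-one | O=C1OC(Cc2cc(OC)cc(OC)c2)(c2ccc(OC)cc2)c2c(OC)cc(OC)cc21 | intermediate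
8 | (Z)-2-[2-(3,5-dimethoxyphenyl)-1-(4-methoxyphenyl)ethenyl]-3,5-dimethoxybenzoic acid | COc1ccc(/C(=C/c2cc(OC)cc(OC)c2)c2c(OC)cc(OC)cc2C(=O)O)cc1 | intermediate
9 | (S)-2-[2-(3,5-dimethoxyphenyl)-1-(4-methoxyphenyl)ethyl]-3,5-dimethoxybenzoic acid | COc1ccc([C@H](Cc2cc(OC)cc(OC)c2)c2c(OC)cc(OC)cc2C(=O)O)cc1 | intermediate
10 | mixed anhydride of 9 with trifluoroacetic acid | COc1ccc([C@H](Cc2cc(OC)cc(OC)c2)c2c(OC)cc(OC)cc2C(=O)OC(=O)C(F)(F)F)cc1 | intermediate (not isolated)
11 | (S)-1,3,6,8-tetramethoxy-11-(4-methoxyphenyl)-10,11-dihydro-5H-dibenzo[a,d][7]annulen-5-one | COc1ccc([C@@H]2Cc3cc(OC)cc(OC)c3C(=O)c3cc(OC)cc(OC)c32)cc1 | intermediate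
12 | (S)-6-hydroxy-1,3,8-trimethoxy-11-(4-methoxyphenyl)-10,11-dihydro-5H-dibenzo[a,d][7]annulen-5-one | COc1ccc([C@@H]2Cc3cc(OC)cc(O)c3C(=O)c3cc(OC)cc(OC)c32)cc1 | intermediate
13 | 4-(benzyloxy)benzyl chloride | ClCc1ccc(OCc2ccccc2)cc1 | starting material
14 | 4-(benzyloxy)benzylmagnesium chloride | Cl[Mg]Cc1ccc(OCc2ccccc2)cc1 | intermediate (not isolated)
15 | tertiary carbinol from addition of 14 to 12 (C7 S; both C8' epimers) | COc1ccc([C@@H]2Cc3cc(OC)cc(O)c3C(O)(Cc3ccc(OCc4ccccc4)cc3)c3cc(OC)cc(OC)c32)cc1 | intermediate (not isolated)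
16 | (S)-5-[4-(benzyloxy)benzylidene]-2,7,9-trimethoxy-10-(4-methoxyphenyl)-10,11-dihydro-5H-dibenzo[a,d][7]annulen-4-ol (E/Z mixture about C8'=C7') | COc1ccc([C@@H]2Cc3cc(OC)cc(O)c3C(=Cc3ccc(OCc4ccccc4)cc3)c3cc(OC)cc(OC)c32)cc1 | intermediate
17 | ortho-quinone methide (a5 carbonyl, a6=C8' double bond, C8' bearing the 4-benzyloxybenzyl group; C7 S) | COc1ccc([C@@H]2CC3=CC(OC)=CC(=O)C3=C(Cc3ccc(OCc4ccccc4)cc3)c3cc(OC)cc(OC)c32)cc1 | intermediate (not isolated)
18 | (5S,10S)-5-[4-(benzyloxy)benzyl]-2,7,9-trimethoxy-10-(4-methoxyphenyl)-10,11-dihydro-5H-dibenzo[a,d][7]annulen-4-ol | COc1ccc([C@@H]2Cc3cc(OC)cc(O)c3[C@H](c3cc(OC)cc(OC)c32)Cc2ccc(OCc3ccccc3)cc2)cc1 | intermediate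
19 | (5S,10S)-5-(4-hydroxybenzyl)-2,7,9-trimethoxy-10-(4-methoxyphenyl)-10,11-dihydro-5H-dibenzo[a,d][7]annulen-4-ol (key-step precursor) | COc1ccc([C@@H]2Cc3cc(OC)cc(O)c3[C@H](c3cc(OC)cc(OC)c32)Cc2ccc(O)cc2)cc1 | intermediate
20 | para-quinone methide at C7' (C7 and C8' as in 19) | COc1ccc([C@@H]2Cc3cc(OC)cc(O)c3[C@H](c3cc(OC)cc(OC)c32)C=C2C=CC(=O)C=C2)cc1 | intermediate (not isolated)
21 | ampelopsin B tetramethyl ether carrying the free 4-hydroxyphenyl group on C7' (7S,7'S,8'S) | COc1ccc([C@@H]2Cc3cc(OC)cc4c3[C@H](c3cc(OC)cc(OC)c32)[C@@H](c2ccc(O)cc2)O4)cc1 | intermediate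
22 | ampelopsin B (7S,7'S,8'S) | Oc1ccc([C@@H]2Cc3cc(O)cc4c3[C@H](c3cc(O)cc(O)c32)[C@@H](c2ccc(O)cc2)O4)cc1 | target

**Totals.** Total step count: 11. Longest linear sequence: 11 steps (from 1 and 2 to 22).

**Steps most likely to fail**

1. Step 10 (proposed new method). What may go wrong:
- the enzyme may not bind or turn over so bulky and hydrophobic a substrate;
- the quinone methide may lose the C8' proton to give a triaryl alkene, or be trapped by water instead of the a5 phenol;
- the product, still a 4-hydroxybenzyl ether, may be oxidised a second time at C7'.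

Fallback with known chemistry, setting out from 18 and coming back at 21:
- The a5 phenol of 18 is acetylated (Ac2O, pyridine) to give the a5 acetate F1, which makes ring A a poor hydride donor.
- Hydrogenolysis (H2, Pd/C) frees the para phenol and gives the acetate phenol F2.
- DDQ in CH2Cl2/MeOH at 0 °C dehydrogenates the 4-alkylphenol to the same type of quinone methide, which methanol traps as the C7' methyl ether F3 (both C7' epimers).
- K2CO3 in MeOH removes the acetate to give the phenol methyl ether F4.
- A trace of TsOH in CH2Cl2 ionises the 4-hydroxybenzyl ether of F4, and the a5 phenol closes the trans dihydrofuran to give 21.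

2. Step 8. What may go wrong: poor facial selectivity at C8' if the resident C7 centre opposes the catalyst (hydride entering anti to the C7 aryl gives the C8' epimer), or slow protonation of the hindered alkene.

Fallback, setting out from 12 and coming back at 18:
- NaBH4 in MeOH/THF reduces the ketone of 12 to the benzhydrol F5 (both C8' epimers).
- Warming the magnesium salt of F5 with excess 14 in THF/toluene at 60 °C expels the benzylic oxygen and gives the ortho-quinone methide carrying hydrogen on C8'.
- The benzyl Grignard reagent adds to C8' in conjugate fashion. Here the carbon group, not hydride, enters anti to the C7 aryl, so the same substrate bias now works for the wanted isomer 18.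

3. Step 4. What may go wrong: slow turnover or low enantioselectivity on a hindered triaryl alkene, or erosion of selectivity by residual E isomer.

Fallback, setting out from 8 and coming back at 9:
- Hydrogenation of 8 over Pd/C (H2, 1 atm, EtOAc) gives the racemic acid F6.
- Classical resolution follows, by crystallisation of the diastereomeric salt F7 with 1-phenylethylamine from ethanol. The amine antipode that gives the less soluble salt with the S acid is chosen by screening.
- Acidification of the salt with dilute HCl liberates 9.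

Further compounds
F1 | step 10 | a5 acetate of 18 (4'-benzyl ether) | COc1ccc([C@@H]2Cc3cc(OC)cc(OC(C)=O)c3[C@H](c3cc(OC)cc(OC)c32)Cc2ccc(OCc3ccccc3)cc2)cc1
F2 | step 10 | a5 acetate of 19 (free 4-hydroxybenzyl group) | COc1ccc([C@@H]2Cc3cc(OC)cc(OC(C)=O)c3[C@H](c3cc(OC)cc(OC)c32)Cc2ccc(O)cc2)cc1
F3 | step 10 | C7' methyl ether of F2 (both C7' epimers) | COc1ccc([C@@H]2Cc3cc(OC)cc(OC(C)=O)c3[C@H](c3cc(OC)cc(OC)c32)C(OC)c2ccc(O)cc2)cc1
F4 | step 10 | C7' methyl ether of 19 (free a5 phenol; both C7' epimers) | COc1ccc([C@@H]2Cc3cc(OC)cc(O)c3[C@H](c3cc(OC)cc(OC)c32)C(OC)c2ccc(O)cc2)cc1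
F5 | step 8 | benzhydrol from reduction of 12 (C7 S; both C8' epimers) | COc1ccc([C@@H]2Cc3cc(OC)cc(O)c3C(O)c3cc(OC)cc(OC)c32)cc1
F6 | step 4 | racemic 2-[2-(3,5-dimethoxyphenyl)-1-(4-methoxyphenyl)ethyl]-3,5-dimethoxybenzoic acid | COc1ccc(C(Cc2cc(OC)cc(OC)c2)c2c(OC)cc(OC)cc2C(=O)O)cc1
F7 | step 4 | 1-phenylethylammonium salt of 9 (amine stereochemistry not shown) | COc1ccc([C@H](Cc2cc(OC)cc(OC)c2)c2c(OC)cc(OC)cc2C(=O)[O-])cc1.CC([NH3+])c1ccccc1
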